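The data stem from a simulated flask on assumed constants; noise was put on by code.

What is left of the J fed tells me how fast J goes. At 10.0 min the blue run holds 46.5% of the charge and the ochre run 45.7%, out of the 66.7% fed so far, so on average 69.2% of what went in is still there.

| setting | blue | ochre | flask |
|---|---|---|---|
| J | 1.5 M (fed, over 15 min) | 1.5 M (fed, over 15 min) | 1.5 M (fed, over 15 min) |
| Q | 25 mM | 40 mM | 18 mM |
| remark | run made earlier; the fed solution adds 0.50 times the starting volume | run made earlier; the fed solution adds 0.50 times the starting volume | the fed solution adds 0.50 times the starting volume |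
| time |  |  | 15 min |

| run | time / min | Z / % | J / % |
|---|---|---|---|
| blue | 1.33 | 0 | 8.9 |
| blue | 2.50 | 0 | 14.5 |
| blue | 4.00 | 0 | 22.8 |
| blue | 6.00 | 0 | 31.2 |
| blue | 10.0 | 0 | 46.5 |
| blue | 20.0 | 2.2 | 39.1 |
| ochre | 3.00 | 0.4 | 17.5 |
| ochre | 6.00 | 0 | 32.1 |
| ochre | 10.0 | 0.4 | 45.7 |
| ochre | 12.0 | 0 | 51.8 |
| ochre | 15.0 | 0.8 | 57.4 |
| ochre | 20.0 | 5.4 | 36.6 |

(readings scatter by 1 percentage point)

- every charge counts on the volume at the start, and the solution that is fed holds the whole dose
- the average divides the monomer in chains by the number of chains begun, living and dead together
- the earlier runs were read with a standard deviation of 1 percentage point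
- the earlier runs do not show the number of chains; that part of a forecast is a guess
- percentages count the whole charge, also what has not yet gone in

1. average number of monomer units in a chain (chains begun, living or dead) at 15 min
2. part of the J that has reacted at 15 min

I turn Q first. If Q carried much of the loss of J, going from 25 mM to 40 mM should part the two J columns, but at 10.0 min they stand 0.8 percentage points apart against a scatter of 1 point, so for this reckoning I let J vanish by itself.

Next I turn the time. Under a steady feed, portions have waited anything from zero up to the time elapsed, and I replace that spread by its mean, half the time elapsed: the mean wait, or mean residence time. At 10.0 min it is 5.00 min, which gives the half-life of J by the mean wait, 9.39 min. As a test, at the end of the feed the wait is 7.50 min, and the rule leaves 57.5%; the ochre run, in a reading I did not use, shows 57.4%.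

The J charge is 1.5 M in both runs, so they do not test it, and the flask has the same. The flask's Q, 18 mM, is below both runs, and I carry the half-life down to it. So I expect 42.5% reacted at 15 min, and I put no number on chains, which the runs do not show. The forecast says 42% reacted and an average chain of 35, the second on the guess “each Q begins one chain”.

The flask gives 42.0% reacted and an average chain of 10.0.

    J → D (k = 0.00130 s⁻¹)
    J + Q → G + Z (k = 3.00 × 10⁻⁴ L mol⁻¹ s⁻¹)
    2 G → X (k = 0.0410 L mol⁻¹ s⁻¹)
    J + G → Z + G, rate k4*[G]*[J] (k = 0.0500 L mol⁻¹ s⁻¹)

My rule left 57.5% of the J charged and the flask holds 58.0% at 15 min, while its average chain stands 3.50 times below the forecast, with 90% of the Q charged still there. Left until 25 min, the neighbouring flask has a mean wait of 17.5 min, since the whole dose went in by 15 min. The same half-life then leaves 27.5% of J. That flask holds 25.3% of J, with 74.7% reacted.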